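Why does this substrate go so slowly? The flask below has been followed for 90.0 min and is asked about at 4.0 h.

the same everywhere: substrate 0.098 M
- theta: reagent in the second phase 1.2 equiv; the very flask that is asked about, followed so far
- flask: reagent in the second phase 1.20 equiv; time 4.0 h; volume of the second phase over the first 1.0

theta run (percent of the substrate charged)

| time / min | substrate / % | target / % |
|---|---|---|
| 15.0 | 94 | 6 |
| 30.0 | 84 | 14 |
| 40.0 | 76 | 16 |
| 60.0 | 63 | 23 |
| 80.0 | 56 | 29 |
| 90.0 | 49 | 24 |

(scatter of a reading: 1.5 percentage points)

- charges count per volume of the first phase; a concentration in a rate is the amount of a species over the volume of its own phase; every rate counts per litre of the first phase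
- the numbers in the tables scatter with a standard deviation of 1.5 percentage points
- the earlier runs hold the two phases in the same ratio of volumes as the flask asked about
- a reading or a percentage of target counts all its forms, free or not
- the reaction counts as stopped when no species that holds the substrate changes by six tenths of a point or more over the second half of the time

- at 4.0 h, what has stopped the reaction, if anything has (forward and back rates have come level / all of the substrate has reacted / it is still moving)
- share of the substrate used up at 4.0 h
- target at 4.0 h, in percent of the substrate charged

How slow, in one number? My assumption is that reagent has to cross from the second phase and reacts soon after it arrives. Crossing is then the slow step, and I take the fast step as keeping pace with it: [reagent in the reaction phase] stays low and level, and the substrate falls pseudo-first-order. I call the slope of ln[substrate] against time the drain constant. The first and last substrate readings give 0.00869 min⁻¹, a half-life of 79.8 min.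

Where is that weak? The readings hold no value of [reagent in the reaction phase], so its level is assumed. But the substrate readings can test it roughly. The stretch up to 60.0 min gives 0.00889 min⁻¹, and the stretch after it gives 0.00838 min⁻¹, a gap inside what the scatter allows.

So what stands at 4.0 h? Carrying the constant on from the last reading, I expect 13.3% substrate left, which is 86.7% used, and still moving.

And target? Its last two readings, 29% and 24%, each carry a scatter of 1.5 percentage points. I would not claim from them that it has turned.

The forecast says it is still moving, with 87% used and 12% target, holding that target is “probably passing on to an unseen species”.

The simulated flask at 4.0 h gives it is still moving, with 89.6% used and 33.2% target, its forms counted.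

    target → over-reaction product (k = 1.40 × 10⁻⁵ min⁻¹)
    target → decomposed product (k = 0.00520 min⁻¹)
    substrate + reagent in the reaction phase → target (k = 1.20 M⁻¹ min⁻¹)
    reagent in the reaction phase ⇌ reagent in the second phase, rate k4*([reagent in the reaction phase] - [reagent in the second phase]/K4) per volume of the first phase (partition coefficient = 1.20, kL = 0.00860 min⁻¹)
    target ⇌ isomer of the product (K = 0.560, k = 0.00790 min⁻¹)
    target ⇌ product in the second phase, rate k6*([target] - [product in the second phase]/K6) per volume of the first phase (partition coefficient = 0.350, kL = 0.00530 min⁻¹)
    substrate + target → side product (k = 0.0420 M⁻¹ min⁻¹)

Reagent in the reaction phase has a half-life by its reaction with the substrate of 0.098 h with the substrate as charged and 0.94 h at 4.00 h, both shorter than the 1.34 h that its crossing constant gives, and its concentration goes from 0.00606 M at 0.400 h to 0.00896 M at 4.00 h. The drain constant of 0.00869 min⁻¹ gave 13.3% substrate at 4.0 h, where the flask holds 10%, and for the same flask read at 2.5 h it gives 29.1% substrate, where the flask holds 27.9%.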